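**Plan**
- Retrosynthesis: the C9 angelate and the C11=C12 alkene (from a C11 tertiary alcohol) go last. The 8α,9α-diol goes back to a C8=C9 alkene, and that alkene with the C7 and C10 hydrogens goes back to a ring B cyclohexa-1,3-diene C7=C8–C9=C10.
- Ring B is then cut at C5–C6 and C8–C9. The diene is the 6π-electrocyclization product of a Z-hexatriene C6=C7–C8=C9–C10=C5, made by Wittig reaction of a ring A enal (CHO = C9) with a three-carbon allylic ylide (C8, C7, C6).
- Enabling feature: ring B has a quaternary C5 next to a CH2 (C6), followed by four contiguous carbons C7–C10 that each carry one substituent on the same face (H, OH, O-acyl, H). This is the pattern left by two cis additions to a cyclohexa-1,3-diene.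
- Forward: (S)-carvone gives the ring A enal (3 steps), the side-chain fragment (fragment 2) gives the phosphonium salt (4 steps), the union closes ring B, then 1,4-H2, OsO4, unmasking of the isopropenyl group and the angelate.
- Stereochemistry: C2 is carvone C5 (retention in the Criegee step); C4 comes from cuprate addition anti to the isopropenyl group; C5 is set in the electrocyclization anti to the C4 methyl; C7, C10 (H2) and C8, C9 (OsO4) are set on the face opposite to the C5 methyl.

Key step: step 8

Remark: eremophilane numbering is used (ring A = C1–C5 and C10, ring B = C5–C10, C11–C13 = isopropenyl); α is the face opposite to the C5 methyl.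

**Step 1**
Reactants: 1 (S)-(+)-carvone
Product: 3 (3S,5S)-2,3-dimethyl-5-(prop-1-en-2-yl)cyclohex-1-en-1-yl trifluoromethanesulfonate, via lithium enolate 2 (not isolated)
Conditions: Me2CuLi, Et2O, −78 to 0 °C; then PhNTf2, THF, 0 °C to rt
Reagents that add atoms: lithium dimethylcuprate, [Li+].C[Cu-]C; N-phenylbis(trifluoromethanesulfonimide), O=S(=O)(N(c1ccccc1)S(=O)(=O)C(F)(F)F)C(F)(F)F
Why: Conjugate addition of Me2CuLi should occur anti to the isopropenyl group, setting the future C4 methyl trans to the future C2 oxygen, and the regiodefined enolate is trapped on oxygen (cuprate addition–enolate triflation).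

**Step 2**
Reactants: 3 (3S,5S)-2,3-dimethyl-5-(prop-1-en-2-yl)cyclohex-1-en-1-yl trifluoromethanesulfonate
Product: 5 (1S,5S)-4,5-dimethyl-3-[(trifluoromethanesulfonyl)oxy]cyclohex-3-en-1-yl acetate, via methoxy hydroperoxide 4 (not isolated)
Conditions: O3, CH2Cl2/MeOH, −78 °C; then Ac2O, Et3N, DMAP (cat.), 0 °C to rt
Reagents that add atoms: ozone, [O-][O+]=O; methanol, CO
Why: Ozone should attack the electron-rich isopropenyl group and not the electron-poor enol triflate, and the peracetate of the methanol-trapped carbonyl oxide undergoes Criegee rearrangement with retention at the migrating ring carbon, giving the C2 acetate directly.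

**Step 3**
Reactants: 5 (1S,5S)-4,5-dimethyl-3-[(trifluoromethanesulfonyl)oxy]cyclohex-3-en-1-yl acetate
Product: 6 (1S,5S)-3-formyl-4,5-dimethylcyclohex-3-en-1-yl acetate
Conditions: Pd(OAc)2 (5 mol %), dppp, CO (1 atm), Et3SiH, Et3N, DMF, 70 °C
Reagents that add atoms: carbon monoxide, [C-]#[O+]
Why: Oxidative addition of the enol triflate to zerovalent palladium, CO insertion and hydride transfer from the silane should give the tetrasubstituted enal (palladium-catalysed formylation of a vinyl triflate) without touching the acetate or a stereocentre.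

**Step 4**
Reactants: 7 ethyl 2-(hydroxymethyl)prop-2-enoate
Product: 8 3-methyl-2-methylidenebutane-1,3-diol
Conditions: MeMgBr (3.3 equiv), THF, −78 to 0 °C; aq. NH4Cl
Reagents that add atoms: methylmagnesium bromide, C[Mg]Br
Why: After deprotonation of the hydroxyl, the ester should take up two equivalents of MeMgBr by 1,2-addition to give the tertiary alcohol (Grignard addition to an ester).

**Step 5**
Reactants: 8 3-methyl-2-methylidenebutane-1,3-diol
Product: 9 3-(bromomethyl)-2-methylbut-3-en-2-ol
Conditions: CBr4, PPh3, CH2Cl2, 0 °C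
Reagents that add atoms: carbon tetrabromide, BrC(Br)(Br)Br
Why: Appel bromination should convert only the primary allylic alcohol, because the tertiary alkoxyphosphonium ion cannot be displaced by SN2.

**Step 6**
Reactants: 9 3-(bromomethyl)-2-methylbut-3-en-2-ol
Product: 10 {[3-(bromomethyl)-2-methylbut-3-en-2-yl]oxy}(triethyl)silane
Conditions: Et3SiOTf, 2,6-lutidine, CH2Cl2, −78 to 0 °C
Reagents that add atoms: triethylsilyl trifluoromethanesulfonate, CC[Si](CC)(CC)OS(=O)(=O)C(F)(F)F
Why: The silyl triflate should silylate the hindered tertiary alcohol under a non-nucleophilic base, which masks the future isopropenyl carbon for the ylide chemistry (silyl ether formation).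

**Step 7**
Reactants: 10 {[3-(bromomethyl)-2-methylbut-3-en-2-yl]oxy}(triethyl)silane
Product: 11 {3-methyl-2-methylidene-3-[(triethylsilyl)oxy]butyl}(triphenyl)phosphonium bromide
Conditions: PPh3, PhMe, 60 °C
Reagents that add atoms: triphenylphosphine, c1ccc(cc1)P(c1ccccc1)c1ccccc1
Why: SN2 quaternization of triphenylphosphine by the primary allylic bromide should give the phosphonium salt for the Wittig reaction.

**Step 8**
Reactants: 6 (1S,5S)-3-formyl-4,5-dimethylcyclohex-3-en-1-yl acetate; 11 {3-methyl-2-methylidene-3-[(triethylsilyl)oxy]butyl}(triphenyl)phosphonium bromide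
Product: 15 (2S,4S,4aR)-4,4a-dimethyl-6-{2-[(triethylsilyl)oxy]propan-2-yl}-1,2,3,4,4a,5-hexahydronaphthalen-2-yl acetate (the 7,9-diene of the eremophilane skeleton), via ylide 12 (not isolated), via E-triene 13 (not isolated), via Z-triene 14 (not isolated)
Conditions: 11, KN(SiMe3)2, THF, −78 °C; 6, −78 °C to rt; then solvent exchange to PhMe, (PhS)2 (10 mol %), 2,6-lutidine (0.2 equiv), 130 °C, sealed tube, ambient light
Reagents that add atoms: none
Why: Allylic ylide 12 olefinates the enal (Wittig reaction) and forges C8=C9 as an E/Z mixture; phenylthiyl radicals interconvert the isomers by reversible addition, and only Z-triene 14 can fold into the s-cis,Z,s-cis helix in which C6 and C5 overlap, so it is drained irreversibly by thermal disrotatory 6π-electrocyclization, which forms C5–C6. The closest known reaction type is the one-pot Wittig/6π-electrocyclization route to cyclohexa-1,3-dienes, and the thermal closure of previtamin D to the pyrocalciferols shows that a methyl-bearing quaternary carbon can be made this way. Ring B closes in a pericyclic six-electron disrotatory mode, giving the C7=C8–C9=C10 diene with C6 as its only new sp3 CH2. The one new stereocentre, C5, is controlled by the C4 methyl: allylic 1,2-strain with the C5 methyl holds it pseudoaxial on ring A, so C6 should bond on the opposite face and the two methyls end up cis. The step needs Z geometry at C8=C9 and closure in preference to the 1,7-hydrogen shift from the C5 methyl to C6; the first is secured by radical equilibration under irreversible drain, the second by the fact that the shifted triene can only revert while the unsubstituted C6 terminus keeps the closure barrier low.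

**Step 9**
Reactants: 15 (2S,4S,4aR)-4,4a-dimethyl-6-{2-[(triethylsilyl)oxy]propan-2-yl}-1,2,3,4,4a,5-hexahydronaphthalen-2-yl acetate
Product: 16 (2S,4S,4aR,6S,8aS)-4,4a-dimethyl-6-{2-[(triethylsilyl)oxy]propan-2-yl}-1,2,3,4,4a,5,6,8a-octahydronaphthalen-2-yl acetate (8-ene with 7α-H and 10α-H)
Conditions: Cr(CO)3(η6-naphthalene) (20 mol %), H2 (50 atm), THF, 45 °C
Reagents that add atoms: none
Why: Zerovalent chromium tricarbonyl catalysts bind an s-cis 1,3-diene as an η4 ligand and deliver both hydrogens to its termini from the metal-bearing face (1,4-hydrogenation); this should be the α face opposite to the C5 methyl, which sets 7α-H and 10α-H (trans ring fusion) and leaves the C8=C9 alkene.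

**Step 10**
Reactants: 16 (2S,4S,4aR,6S,8aS)-4,4a-dimethyl-6-{2-[(triethylsilyl)oxy]propan-2-yl}-1,2,3,4,4a,5,6,8a-octahydronaphthalen-2-yl acetate
Product: 17 (2S,4S,4aR,6S,7R,8S,8aR)-7,8-dihydroxy-4,4a-dimethyl-6-{2-[(triethylsilyl)oxy]propan-2-yl}decahydronaphthalen-2-yl acetate (8α,9α-diol)
Conditions: OsO4 (5 mol %), NMO, acetone/H2O, rt
Reagents that add atoms: N-methylmorpholine N-oxide, C[N+]1([O-])CCOCC1; water, O
Why: Upjohn dihydroxylation is a syn addition of OsO4 to the only alkene, and the β face is shielded by the C5 methyl and the C7 side chain, so the 8α,9α-diol should form.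

**Step 11**
Reactants: 17 (2S,4S,4aR,6S,7R,8S,8aR)-7,8-dihydroxy-4,4a-dimethyl-6-{2-[(triethylsilyl)oxy]propan-2-yl}decahydronaphthalen-2-yl acetate
Product: 18 (2S,4S,4aR,6S,7R,8S,8aR)-7,8-dihydroxy-6-(2-hydroxypropan-2-yl)-4,4a-dimethyldecahydronaphthalen-2-yl acetate
Conditions: HF·pyridine, pyridine, THF, 0 °C to rt
Reagents that add atoms: none
Why: Buffered fluoride should cleave the tertiary silyl ether without touching the acetate (desilylation).

**Step 12**
Reactants: 18 (2S,4S,4aR,6S,7R,8S,8aR)-7,8-dihydroxy-6-(2-hydroxypropan-2-yl)-4,4a-dimethyldecahydronaphthalen-2-yl acetate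
Product: 21 (2S,4S,4aR,6R,7R,8S,8aR)-7,8-dihydroxy-4,4a-dimethyl-6-(prop-1-en-2-yl)decahydronaphthalen-2-yl acetate, via triol phenylboronate 19 (not isolated), via isopropenyl phenylboronate 20 (not isolated)
Conditions: PhB(OH)2, 4 Å MS, CH2Cl2, rt; SOCl2, pyridine, −40 to 0 °C; then H2O2, NaHCO3, THF/H2O, 0 °C
Reagents that add atoms: none
Why: The cis-diol is masked in the flask as its cyclic phenylboronate, the tertiary chlorosulfite then undergoes pyridine-mediated E2 elimination in which the accessible methyl hydrogens should be taken in preference to the hindered C7–H (dehydration to the isopropenyl group), and oxidative work-up releases the diol.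

**Step 13**
Reactants: 21 (2S,4S,4aR,6R,7R,8S,8aR)-7,8-dihydroxy-4,4a-dimethyl-6-(prop-1-en-2-yl)decahydronaphthalen-2-yl acetate; 22 angelic acid [(2Z)-2-methylbut-2-enoic acid]
Product: 24 (1S,2R,3R,4aR,5S,7S,8aR)-7-acetoxy-2-hydroxy-4a,5-dimethyl-3-(prop-1-en-2-yl)decahydronaphthalen-1-yl (2Z)-2-methylbut-2-enoate (target), via mixed anhydride 23 (not isolated)
Conditions: 22, 2,4,6-trichlorobenzoyl chloride, Et3N, PhMe, rt; then 21, 75 °C
Reagents that add atoms: none
Why: Yamaguchi esterification through the mixed anhydride should acylate the equatorial C9 hydroxyl in preference to the axial C8 hydroxyl, which is flanked by the C7 isopropenyl group, and the DMAP-free conditions should preserve the Z geometry of the angelate.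

**Compound list**
1 | (S)-(+)-carvone | CC1=CC[C@@H](CC1=O)C(C)=C | starting material
2 | lithium (3S,5S)-2,3-dimethyl-5-(prop-1-en-2-yl)cyclohex-1-en-1-olate | [Li+].[O-]C1=C(C)[C@@H](C)C[C@H](C(C)=C)C1 | intermediate
3 | (3S,5S)-2,3-dimethyl-5-(prop-1-en-2-yl)cyclohex-1-en-1-yl trifluoromethanesulfonate | O=S(=O)(OC1=C(C)[C@@H](C)C[C@H](C(C)=C)C1)C(F)(F)F | intermediate
4 | (3S,5S)-5-(1-hydroperoxy-1-methoxyethyl)-2,3-dimethylcyclohex-1-en-1-yl trifluoromethanesulfonate (epimers at the peroxy carbon) | O=S(=O)(OC1=C(C)[C@@H](C)C[C@H](C(C)(OC)OO)C1)C(F)(F)F | intermediate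
5 | (1S,5S)-4,5-dimethyl-3-[(trifluoromethanesulfonyl)oxy]cyclohex-3-en-1-yl acetate | O=S(=O)(OC1=C(C)[C@@H](C)C[C@H](OC(C)=O)C1)C(F)(F)F | intermediate
6 | (1S,5S)-3-formyl-4,5-dimethylcyclohex-3-en-1-yl acetate | O=CC1=C(C)[C@@H](C)C[C@H](OC(C)=O)C1 | intermediate
7 | ethyl 2-(hydroxymethyl)prop-2-enoate | C=C(CO)C(=O)OCC | starting material
8 | 3-methyl-2-methylidenebutane-1,3-diol | C=C(CO)C(C)(C)O | intermediate
9 | 3-(bromomethyl)-2-methylbut-3-en-2-ol | C=C(CBr)C(C)(C)O | intermediate
10 | {[3-(bromomethyl)-2-methylbut-3-en-2-yl]oxy}(triethyl)silane | C=C(CBr)C(C)(C)O[Si](CC)(CC)CC | intermediate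
11 | {3-methyl-2-methylidene-3-[(triethylsilyl)oxy]butyl}(triphenyl)phosphonium bromide | C=C(C[P+](c1ccccc1)(c1ccccc1)c1ccccc1)C(C)(C)O[Si](CC)(CC)CC.[Br-] | intermediate
12 | {3-methyl-2-methylidene-3-[(triethylsilyl)oxy]butylidene}(triphenyl)phosphorane | C=C(C=P(c1ccccc1)(c1ccccc1)c1ccccc1)C(C)(C)O[Si](CC)(CC)CC | intermediate
13 | (1S,5S)-4,5-dimethyl-3-{(1E)-4-methyl-3-methylidene-4-[(triethylsilyl)oxy]pent-1-en-1-yl}cyclohex-3-en-1-yl acetate | C=C(/C=C/C1=C(C)[C@@H](C)C[C@H](OC(C)=O)C1)C(C)(C)O[Si](CC)(CC)CC | intermediate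
14 | (1S,5S)-4,5-dimethyl-3-{(1Z)-4-methyl-3-methylidene-4-[(triethylsilyl)oxy]pent-1-en-1-yl}cyclohex-3-en-1-yl acetate | C=C(/C=C\C1=C(C)[C@@H](C)C[C@H](OC(C)=O)C1)C(C)(C)O[Si](CC)(CC)CC | intermediate
15 | (2S,4S,4aR)-4,4a-dimethyl-6-{2-[(triethylsilyl)oxy]propan-2-yl}-1,2,3,4,4a,5-hexahydronaphthalen-2-yl acetate | CC(C)(O[Si](CC)(CC)CC)C1C[C@]2(C)[C@@H](C)C[C@H](OC(C)=O)CC2=CC=1 | intermediate
16 | (2S,4S,4aR,6S,8aS)-4,4a-dimethyl-6-{2-[(triethylsilyl)oxy]propan-2-yl}-1,2,3,4,4a,5,6,8a-octahydronaphthalen-2-yl acetate | CC(C)(O[Si](CC)(CC)CC)[C@H]1C[C@]2(C)[C@@H](C)C[C@H](OC(C)=O)C[C@H]2C=C1 | intermediate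
17 | (2S,4S,4aR,6S,7R,8S,8aR)-7,8-dihydroxy-4,4a-dimethyl-6-{2-[(triethylsilyl)oxy]propan-2-yl}decahydronaphthalen-2-yl acetate | CC(C)(O[Si](CC)(CC)CC)[C@H]1C[C@]2(C)[C@@H](C)C[C@H](OC(C)=O)C[C@H]2[C@H](O)[C@@H]1O | intermediate
18 | (2S,4S,4aR,6S,7R,8S,8aR)-7,8-dihydroxy-6-(2-hydroxypropan-2-yl)-4,4a-dimethyldecahydronaphthalen-2-yl acetate | CC(C)(O)[C@H]1C[C@]2(C)[C@@H](C)C[C@H](OC(C)=O)C[C@H]2[C@H](O)[C@@H]1O | intermediate
19 | cyclic phenylboronate of 18 (boron bridging the C8 and C9 oxygens, tertiary hydroxyl free) | CC(C)(O)[C@H]1C[C@]2(C)[C@@H](C)C[C@H](OC(C)=O)C[C@H]2[C@@H]3OB(c4ccccc4)O[C@H]13 | intermediate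
20 | cyclic phenylboronate of 21 (boron bridging the C8 and C9 oxygens) | C=C(C)[C@H]1C[C@]2(C)[C@@H](C)C[C@H](OC(C)=O)C[C@H]2[C@@H]3OB(c4ccccc4)O[C@H]13 | intermediate
21 | (2S,4S,4aR,6R,7R,8S,8aR)-7,8-dihydroxy-4,4a-dimethyl-6-(prop-1-en-2-yl)decahydronaphthalen-2-yl acetate | C=C(C)[C@H]1C[C@]2(C)[C@@H](C)C[C@H](OC(C)=O)C[C@H]2[C@H](O)[C@@H]1O | intermediate
22 | angelic acid, (2Z)-2-methylbut-2-enoic acid | C/C=C(/C)C(=O)O | starting material
23 | (2Z)-2-methylbut-2-enoic 2,4,6-trichlorobenzoic anhydride | C/C=C(/C)C(=O)OC(=O)c1c(Cl)cc(Cl)cc1Cl | intermediate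
24 | (1S,2R,3R,4aR,5S,7S,8aR)-7-acetoxy-2-hydroxy-4a,5-dimethyl-3-(prop-1-en-2-yl)decahydronaphthalen-1-yl (2Z)-2-methylbut-2-enoate | C=C(C)[C@H]1C[C@]2(C)[C@@H](C)C[C@H](OC(C)=O)C[C@H]2[C@H](OC(=O)/C(C)=C\C)[C@@H]1O | target

**Count and risks**
Total step count: 13. Longest linear sequence: 10 steps (4, 5, 6, 7, 8, 9, 10, 11, 12, 13), running from ethyl 2-(hydroxymethyl)prop-2-enoate through the phosphonium salt to the target; the carvone branch contributes 3 steps (1–3) before the union in step 8.

Most likely to fail: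

Step 8. The E-triene may not be funnelled completely to the Z-triene, or reversible 1,7-hydrogen shifts may divert the triene before it closes and, where the C4 hydrogen takes part, erode the configuration at C4. The fallback sets out from 6 (with 10) and comes back at 15 by a stepwise Horner–Wittig route with fixed geometry. Arbuzov reaction of 10 with Ph2POEt gives the allylic phosphine oxide F1. Its lithio derivative (n-BuLi, THF, −78 °C) adds to 6 and, after protonation at low temperature, gives the erythro β-hydroxy phosphine oxide F2, which is separated from the threo isomer. Stereospecific syn-elimination (NaH, DMF) then gives the Z-triene 14 alone, and heating it in PhMe closes it to 15.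

Step 9. The catalyst may not turn over on a diene whose two termini are both fully substituted, or hydrogen may be delivered 1,2.

Step 12. Elimination may run toward C7 (the more substituted alkene), the tertiary centre may ionise and rearrange, or the boronate may bridge the tertiary and C8 oxygens instead of the cis-diol. The fallback sets out from 17 and comes back at 21 and replaces the E2 dehydration by a thermal syn-elimination with the diol held as an acetal. Treating 17 with 2,2-dimethoxypropane and PPTS gives the acetonide F3, and Bu4NF gives the tertiary alcohol F4. NaN(SiMe3)2, CS2 and then MeI (THF, −78 to 0 °C) give the S-methyl xanthate F5, which on warming in PhMe undergoes Chugaev elimination to the isopropenyl acetonide F6. Aqueous AcOH then releases 21.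

**Further compounds**
F1 | step 8 | {3-methyl-2-methylidene-3-[(triethylsilyl)oxy]butyl}(diphenyl)phosphine oxide | C=C(CP(=O)(c1ccccc1)c1ccccc1)C(C)(C)O[Si](CC)(CC)CC
F2 | step 8 | erythro β-hydroxy phosphine oxide adduct of F1 and 6 (one of the two erythro diastereomers drawn; both give 14) | O[C@@H](C1=C(C)[C@@H](C)C[C@H](OC(C)=O)C1)[C@H](P(=O)(c1ccccc1)c1ccccc1)C(=C)C(C)(C)O[Si](CC)(CC)CC
F3 | step 12 | 8,9-O-isopropylidene acetal of 17 | CC(C)(O[Si](CC)(CC)CC)[C@H]1C[C@]2(C)[C@@H](C)C[C@H](OC(C)=O)C[C@H]2[C@@H]3OC(C)(C)O[C@H]13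
F4 | step 12 | 8,9-O-isopropylidene acetal of 18 | CC(C)(O)[C@H]1C[C@]2(C)[C@@H](C)C[C@H](OC(C)=O)C[C@H]2[C@@H]3OC(C)(C)O[C@H]13
F5 | step 12 | S-methyl xanthate of F4 at the tertiary oxygen | CSC(=S)OC(C)(C)[C@H]1C[C@]2(C)[C@@H](C)C[C@H](OC(C)=O)C[C@H]2[C@@H]3OC(C)(C)O[C@H]13
F6 | step 12 | 8,9-O-isopropylidene acetal of 21 | C=C(C)[C@H]1C[C@]2(C)[C@@H](C)C[C@H](OC(C)=O)C[C@H]2[C@@H]3OC(C)(C)O[C@H]13
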